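**Substrate left.** Of the substrate in the amber run, 91.2 % is left at 10.0 s and 58.3 % at 60.0 s. These two readings give the half-life of the substrate, the time in which whatever substrate is present halves: 1.29 min, a value read with the scatter of the readings. It predicts 76.2 % at 30.0 s, and the reading there is 76.3 %. That is a pseudo-first-order fall.

- amber: substrate 0.058 M; partner 0.058 M; free catalyst 3.5 mM; second catalyst 0.55 mM; added ligand 3.5 mM; run made earlier
- flask: substrate 0.058 M; partner 0.0580 M; free catalyst 3.5 mM; second catalyst 1.1 mM; added ligand 3.5 mM

amber run (percent of the substrate charged)

| time / s | target / % | substrate / % |
|---|---|---|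
| 10.0 | 0.6 | 91.2 |
| 12.0 | 1.1 | 90.0 |
| 20.0 | 2.2 | 83.9 |
| 30.0 | 4.5 | 76.3 |
| 50.0 | 11.3 | 63.8 |
| 60.0 | 13.0 | 58.3 |

(standard deviation of a reading: 0.3 percentage points)

- no earlier run changes the charge of free catalyst; that part of a forecast is a guess
- "the catalyst" is free catalyst with its forms; second catalyst is a second catalyst
- no earlier run changes the charge of second catalyst; that part of a forecast is a guess

- factor on the rate of making target when 30 % of the substrate are converted if free catalyst is charged twice over
- factor on the rate when 30 % of the substrate are converted if free catalyst is charged at 0.40 mM instead

**The curves.** My guess, since no run changes it, is that the second catalyst leaves this half-life alone. In the new flask c(substrate) then starts down at 0.0311 M min⁻¹. It passes 30 % conversion at 0.664 min, and the curve bends on toward zero. Target starts flat in the amber run, at 0.6 % after 10.0 s. In the amber run at 60.0 s it stands at 13.0 %, less than the 41.7 % of substrate gone. The gap is 16.6 mM, more than both catalyst charges together.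

**Two estimates.** Suppose the half-life goes inversely with the free catalyst charge. Substrate loss at 0.664 min, in the new flask 0.0218 M min⁻¹, then changes by a factor 0.114 at the low charge, and I take that as my figure for the rate of making target. For the double charge my guess is a factor below 2. The forecast gives 1.15 for the double charge and 0.26 for the low charge, assuming that “free catalyst drives step one and second catalyst drives step two”. At the low charge its factor is larger than mine.

**The result.** The simulation gives 1.38 for the double charge and 0.106 for the low charge; at the same conversion with the low charge, 70.4 % of the catalyst is idle complex.

    second catalyst + open intermediate ⇌ catalyst intermediate (K = 25.0 M⁻¹, k = 1700 M⁻¹ s⁻¹)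
    partner + catalyst intermediate → second catalyst + target (k = 23.0 M⁻¹ s⁻¹)
    free catalyst + added ligand ⇌ idle complex, settled at all times (K = 740 M⁻¹)
    substrate + free catalyst → free catalyst + open intermediate (k = 5.60 M⁻¹ s⁻¹)

Counted in half-lives, 5.00 min leaves 6.81 % of the substrate, and the flask holds 6.8 %. Free catalyst is 1.60 mM in this flask and 0.118 mM at the low charge; scaled inversely with it, the half-life comes to 17.5 min. At 30 % conversion with the low charge, that half-life means substrate lost at 0.001610 M min⁻¹, and target is made there at 0.001615 M min⁻¹.

The runs are simulated from invented constants, and the scatter is random.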